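**Retrosynthetic overview**
1. The β-lactone is closed last from a cis β-hydroxy acid (C2 carboxyl, C3 hydroxyl of the hydrindene); the butyrate comes from a CH2OH that was the CHO arm on C4.
2. Key disconnection: the cyclohexene ring (C3a, C4, C5, C6, C7, C7a) plus the exocyclic CH2O carbon on C4 is a contracted cycloheptene. C4 is a ring CH that carries a one-carbon oxygenated arm and sits next to C5H2, so C4–CH(O) is what remains of a ring CH=CH; an oxidative 1,2-shift on the C4=C5 alkene of a 5–7 fused 1,4-diene gives this constitution whichever alkene carbon leaves the ring.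
3. The hexahydroazulene comes from a rhodium-catalysed intramolecular [5+2] cycloaddition of an alkyne with a vinylcyclopropane, which forms the five- and seven-membered rings and the tetrasubstituted alkene together.
4. The acyclic yne–vinylcyclopropane comes from an Evans syn aldol of an alkynoyl oxazolidinone with (E)-3-cyclopropylacrolein (sets C2 and C3).
5. The quaternary centre comes from copper-catalysed asymmetric conjugate methylation of a 3-alkynylcyclohexenone, then C=O to CMe2. Ring order: trimethylcyclohexane (from a bought cyclohexenone), five- and seven-membered rings together, seven to six, β-lactone.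

Key step: step 11

Remark: the facial sense of the copper–NHC catalyst in step 2 is assumed to follow from the ligand antipode, which is chosen to give the (S) ketone. Compounds 20–28 and the target are numbered as 2,3,3a,4,5,6-hexahydro-1H-indenes (C7=C7a), compound 19 as a 1,2,3,3a,6,7-hexahydroazulene.

**Route**

Step 1
Reactants: 1 3-ethoxycyclohex-2-en-1-one; 2 ethynyltrimethylsilane
Product: 4 3-[(trimethylsilyl)ethynyl]cyclohex-2-en-1-one, via tertiary alkynyl carbinol 3 (not isolated)
Conditions: 2, n-BuLi, THF, −78 °C; then 1, −78 → 0 °C; then 2 M HCl, rt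
Reagents that add atoms: none
Why: 1,2-addition of the lithium acetylide to the vinylogous ester and acid-promoted hydrolysis–dehydration (Stork–Danheiser transposition) should give the β-alkynyl enone; no stereocentre is formed.

Step 2
Reactants: 4 3-[(trimethylsilyl)ethynyl]cyclohex-2-en-1-one
Product: 5 (S)-3-methyl-3-[(trimethylsilyl)ethynyl]cyclohexan-1-one
Conditions: MeMgBr, Cu(OTf)2 (cat.), chiral imidazolinium salt (NHC precursor, cat.), Et2O, −30 °C; then 1 M HCl
Reagents that add atoms: methylmagnesium bromide, C[Mg]Br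
Why: copper-catalysed asymmetric conjugate addition of a Grignard reagent to a cyclic enynone, a substrate class on which NHC–copper catalysts favour 1,4- over 1,6-addition, should build the methyl/alkynyl quaternary centre, whose configuration is set by the ligand antipode.

Step 3
Reactants: 5 (S)-3-methyl-3-[(trimethylsilyl)ethynyl]cyclohexan-1-one
Product: 6 (S)-trimethyl[(1,3,3-trimethylcyclohexyl)ethynyl]silane
Conditions: Me2Zn, TiCl4, CH2Cl2, −40 °C (gives Me2TiCl2); then 5, −40 → 0 °C
Reagents that add atoms: dimethylzinc, C[Zn]C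
Why: Reetz geminal dimethylation (methyl addition, ionisation of the tertiary titanium alkoxide, second methyl transfer to the tertiary cation) should turn C=O into CMe2 without touching the quaternary stereocentre two bonds away.

Step 4
Reactants: 6 (S)-trimethyl[(1,3,3-trimethylcyclohexyl)ethynyl]silane
Product: 8 5-[(S)-1,3,3-trimethylcyclohexyl]pent-4-yn-1-ol, via lithium acetylide 7 (not isolated)
Conditions: MeLi·LiBr, THF, 0 °C → rt; then BF3·OEt2, oxetane, −78 °C; then H2O
Reagents that add atoms: oxetane, C1COC1
Why: Si–C(sp) cleavage by MeLi should give the lithium acetylide, which opens BF3-activated oxetane by SN2 attack (Yamaguchi-type alkynylation) to the three-carbon-homologated primary alcohol.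

Step 5
Reactants: 8 5-[(S)-1,3,3-trimethylcyclohexyl]pent-4-yn-1-ol
Product: 10 5-[(S)-1,3,3-trimethylcyclohexyl]pent-4-ynoic acid, via aldehyde 9 (not isolated)
Conditions: TEMPO (cat.), PhI(OAc)2, MeCN/H2O, rt
Reagents that add atoms: water, O
Why: oxoammonium-mediated oxidation (TEMPO/PhI(OAc)2) in aqueous acetonitrile should take the primary alcohol through the aldehyde hydrate to the acid and leave the hindered alkyne alone.

Step 6
Reactants: 10 5-[(S)-1,3,3-trimethylcyclohexyl]pent-4-ynoic acid; 11 (R)-4-benzyloxazolidin-2-one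
Product: 13 (R)-4-benzyl-3-{5-[(S)-1,3,3-trimethylcyclohexyl]pent-4-ynoyl}oxazolidin-2-one, via mixed pivalic anhydride 12 (not isolated)
Conditions: t-BuCOCl, Et3N, THF, −20 °C; then 11, LiCl, rt
Reagents that add atoms: none
Why: N-acylation of the oxazolidinone by the mixed anhydride under LiCl/Et3N activation should attach the Evans auxiliary, attack occurring at the less hindered carbonyl.

Step 7
Reactants: 14 cyclopropanecarbaldehyde
Product: 15 (E)-3-cyclopropylprop-2-enal
Conditions: Ph3P=CHCHO, toluene, 80 °C
Reagents that add atoms: (triphenylphosphoranylidene)acetaldehyde, O=CC=P(c1ccccc1)(c1ccccc1)c1ccccc1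
Why: Wittig olefination with the stabilised formyl ylide should give the (E)-enal.

Step 8
Reactants: 13 (R)-4-benzyl-3-{5-[(S)-1,3,3-trimethylcyclohexyl]pent-4-ynoyl}oxazolidin-2-one; 15 (E)-3-cyclopropylprop-2-enal
Product: 17 (2R,3S,4E) syn aldol adduct, via boron enolate 16 (not isolated)
Conditions: n-Bu2BOTf, i-Pr2NEt, CH2Cl2, −78 → 0 °C; then 15, −78 → 0 °C; then pH 7 buffer, MeOH, H2O2, 0 °C
Reagents that add atoms: none
Why: Evans syn aldol, in which the (Z)-boron enolate reacts through a closed Zimmerman–Traxler transition state on the face away from the benzyl group, so that the (R)-auxiliary should set 2R and 3S (the syn pair that becomes the cis C2/C3 pair of the lactone).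

Step 9
Reactants: 17 (2R,3S,4E) syn aldol adduct
Product: 18 triisopropylsilyl ether of 17
Conditions: TIPSOTf, 2,6-lutidine, CH2Cl2, 0 °C → rt
Reagents that add atoms: triisopropylsilyl trifluoromethanesulfonate, CC(C)[Si](OS(=O)(=O)C(F)(F)F)(C(C)C)C(C)C
Why: silylation of the hindered secondary allylic alcohol with the silyl triflate gives an ether robust enough for the acidic media of steps 11 and 12.

Step 10
Reactants: 18 triisopropylsilyl ether of 17
Product: 19 (2R,3S,3aR)-hexahydroazulene imide
Conditions: [Rh(CO)2Cl]2 (5 mol %), toluene, 90 °C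
Reagents that add atoms: none
Why: Wender-type intramolecular [5+2] cycloaddition catalysed by monovalent rhodium (cyclopropane cleavage to a rhodium allyl, alkyne insertion forming the C8a–C3a bond and the five-membered ring, reductive elimination closing the seven-membered ring) should give the 5–7 fused 1,4-diene with the tetrasubstituted C8=C8a alkene, the C3a centre being set by the allylic silyloxy stereocentre, whose bulky OSi group takes the position remote from the rhodium-bound allyl carbon in the insertion and so ends cis to H-3a.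

Step 11
Reactants: 19 (2R,3S,3aR)-hexahydroazulene imide
Product: 20 (2R,3S,3aR,4R)-4-(dimethoxymethyl)hexahydroindene imide
Conditions: Tl(NO3)3·3H2O, MeOH, −20 → 0 °C
Reagents that add atoms: methanol, CO
Why: Trans-methoxythallation of the exposed cis C4=C5 alkene (Tl(NO3)3 on the face anti to the silyloxy group, methanol anti to thallium) is followed by reductive heterolysis of the C–Tl bond (trivalent to monovalent thallium) with a concerted 1,2-shift of the antiperiplanar ring C–C bond, and the exocyclic methoxycarbenium ion is trapped by methanol as the dimethyl acetal. The closest known reaction is the oxythallation ring contraction of simple cycloalkenes (cycloheptene to cyclohexanecarbaldehyde dimethyl acetal), which is also known with trivalent iodine reagents such as PhI(OH)OTs. The six-membered ring is closed by this suprafacial 1,2-alkyl shift with inversion at the thallium-bearing carbon, not by a cyclisation, and either regiochemistry of the addition gives the same constitution because whichever alkene carbon leaves the ring becomes the acetal carbon on the one that stays. The new C4 centre should arise as 4R (acetal carbon on the face that carried thallium, anti to H-3a) under the facial bias of the silyloxy group, but it need not be controlled because step 12 equilibrates it. The step needs chemoselectivity for the cis-disubstituted alkene over the tetrasubstituted C8=C8a alkene and a ring-bond shift in place of a hydride shift: the first is secured by the quaternary trimethylcyclohexyl group, which shields both faces of C8=C8a (oxymetallation is strongly retarded by alkene substitution), the second by the flexible seven-membered ring, which can place the C–Tl bond equatorial and antiperiplanar to a ring bond.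

Step 12
Reactants: 20 (2R,3S,3aR,4R)-4-(dimethoxymethyl)hexahydroindene imide
Product: 22 (2R,3S,3aR,4S)-4-formylhexahydroindene imide, via C4-epimeric aldehyde 21 (not isolated)
Conditions: PPTS, acetone/H2O, 50 °C; then DBU (cat.), CH2Cl2, rt
Reagents that add atoms: water, O
Why: acetal hydrolysis followed by base-mediated enolisation should equilibrate C4, the only centre alpha to the aldehyde, to the isomer with the formyl group equatorial and cis to H-3a (expected to be favoured, the minor epimer being recycled).

Step 13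
Reactants: 22 (2R,3S,3aR,4S)-4-formylhexahydroindene imide
Product: 23 (2R,3S,3aR,4S)-4-(hydroxymethyl)hexahydroindene imide
Conditions: NaBH4, THF/EtOH, −40 °C
Reagents that add atoms: none
Why: chemoselective borohydride reduction of the aldehyde at low temperature, where the imide reacts much more slowly, fixes C4 against further epimerisation.

Step 14
Reactants: 23 (2R,3S,3aR,4S)-4-(hydroxymethyl)hexahydroindene imide
Product: 24 (2R,3S,3aR,4S)-4-(butanoyloxymethyl)hexahydroindene imide
Conditions: n-PrCOCl, pyridine, DMAP (cat.), CH2Cl2, 0 °C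
Reagents that add atoms: butanoyl chloride, CCCC(Cl)=O
Why: DMAP-catalysed O-acylation (nucleophilic catalysis) of the primary alcohol should install the butyrate.

Step 15
Reactants: 24 (2R,3S,3aR,4S)-4-(butanoyloxymethyl)hexahydroindene imide
Product: 26 silyloxy carboxylic acid, via peroxy acid 25 (not isolated)
Conditions: LiOH, H2O2, THF/H2O, 0 °C; then Na2SO3; then 1 M HCl
Reagents that add atoms: hydrogen peroxide, OO
Why: Evans hydroperoxide cleavage, in which the small and highly nucleophilic hydroperoxide anion attacks the exocyclic imide carbonyl and the peracid formed is reduced by sulfite, should free the acid while the simple primary ester reacts far more slowly at 0 °C.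

Step 16
Reactants: 26 silyloxy carboxylic acid
Product: 27 cis β-hydroxy acid
Conditions: HF·pyridine, THF, 0 °C → rt
Reagents that add atoms: none
Why: fluoride-mediated Si–O cleavage under acidic conditions should free the C3 hydroxyl without touching the butyrate, the acid or the alkene.

Step 17
Reactants: 27 cis β-hydroxy acid
Product: 29 target, via carboxylic sulfonic anhydride 28 (not isolated)
Conditions: PhSO2Cl, pyridine, 0 → 4 °C
Reagents that add atoms: none
Why: β-lactonisation by carboxyl activation (Adam's benzenesulfonyl chloride/pyridine method) lets the cis hydroxyl attack the mixed anhydride with retention at C3, giving the cis-fused β-lactone.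

**Compound list**
1 | 3-ethoxycyclohex-2-en-1-one | CCOC1=CC(=O)CCC1 | starting material
2 | ethynyltrimethylsilane | C#C[Si](C)(C)C | starting material
3 | 3-ethoxy-1-[(trimethylsilyl)ethynyl]cyclohex-2-en-1-ol (racemic, formed as its lithium alkoxide) | CCOC1=CC(O)(C#C[Si](C)(C)C)CCC1 | intermediate (not isolated)
4 | 3-[(trimethylsilyl)ethynyl]cyclohex-2-en-1-one | C[Si](C)(C)C#CC1=CC(=O)CCC1 | intermediate
5 | (S)-3-methyl-3-[(trimethylsilyl)ethynyl]cyclohexan-1-one | C[Si](C)(C)C#C[C@@]1(C)CCCC(=O)C1 | intermediate
6 | (S)-trimethyl[(1,3,3-trimethylcyclohexyl)ethynyl]silane | C[Si](C)(C)C#C[C@@]1(C)CCCC(C)(C)C1 | intermediate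
7 | lithium [(S)-1,3,3-trimethylcyclohexyl]acetylide | [Li]C#C[C@@]1(C)CCCC(C)(C)C1 | intermediate (not isolated)
8 | 5-[(S)-1,3,3-trimethylcyclohexyl]pent-4-yn-1-ol | OCCCC#C[C@@]1(C)CCCC(C)(C)C1 | intermediate
9 | 5-[(S)-1,3,3-trimethylcyclohexyl]pent-4-ynal | O=CCCC#C[C@@]1(C)CCCC(C)(C)C1 | intermediate (not isolated)
10 | 5-[(S)-1,3,3-trimethylcyclohexyl]pent-4-ynoic acid | OC(=O)CCC#C[C@@]1(C)CCCC(C)(C)C1 | intermediate
11 | (R)-4-benzyloxazolidin-2-one | O=C1OC[C@@H](Cc2ccccc2)N1 | starting material
12 | 5-[(S)-1,3,3-trimethylcyclohexyl]pent-4-ynoic pivalic anhydride | CC(C)(C)C(=O)OC(=O)CCC#C[C@@]1(C)CCCC(C)(C)C1 | intermediate (not isolated)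
13 | (R)-4-benzyl-3-{5-[(S)-1,3,3-trimethylcyclohexyl]pent-4-ynoyl}oxazolidin-2-one | O=C(CCC#C[C@@]1(C)CCCC(C)(C)C1)N2C(=O)OC[C@H]2Cc3ccccc3 | intermediate
14 | cyclopropanecarbaldehyde | O=CC1CC1 | starting material
15 | (E)-3-cyclopropylprop-2-enal | O=C/C=C/C1CC1 | intermediate
16 | (Z)-dibutylboron enolate of 13 | CCCCB(CCCC)O/C(N4C(=O)OC[C@H]4Cc5ccccc5)=C\CC#C[C@@]3(C)CCCC(C)(C)C3 | intermediate (not isolated)
17 | (R)-4-benzyl-3-[(2R,3S,4E)-5-cyclopropyl-3-hydroxy-2-{3-[(S)-1,3,3-trimethylcyclohexyl]prop-2-yn-1-yl}pent-4-enoyl]oxazolidin-2-one | O=C(N4C(=O)OC[C@H]4Cc5ccccc5)[C@H](CC#C[C@@]3(C)CCCC(C)(C)C3)[C@@H](O)/C=C/C1CC1 | intermediate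
18 | 3-O-triisopropylsilyl ether of 17 (2R,3S,4E) | O=C(N4C(=O)OC[C@H]4Cc5ccccc5)[C@H](CC#C[C@@]3(C)CCCC(C)(C)C3)[C@@H](O[Si](C(C)C)(C(C)C)C(C)C)/C=C/C1CC1 | intermediate
19 | (R)-4-benzyl-3-{[(2R,3S,3aR)-3-(triisopropylsilyloxy)-8-[(S)-1,3,3-trimethylcyclohexyl]-1,2,3,3a,6,7-hexahydroazulen-2-yl]carbonyl}oxazolidin-2-one (H-3a cis to OSi and to the acyl group) | O=C(N4C(=O)OC[C@H]4Cc5ccccc5)[C@@H]1CC2=C([C@@]3(C)CCCC(C)(C)C3)CCC=C[C@H]2[C@@H]1O[Si](C(C)C)(C(C)C)C(C)C | intermediate
20 | (R)-4-benzyl-3-{[(2R,3S,3aR,4R)-4-(dimethoxymethyl)-3-(triisopropylsilyloxy)-7-[(S)-1,3,3-trimethylcyclohexyl]-2,3,3a,4,5,6-hexahydro-1H-inden-2-yl]carbonyl}oxazolidin-2-one (acetal arm trans to H-3a) | O=C(N4C(=O)OC[C@H]4Cc5ccccc5)[C@@H]1CC2=C([C@@]3(C)CCCC(C)(C)C3)CC[C@@H](C(OC)OC)[C@H]2[C@@H]1O[Si](C(C)C)(C(C)C)C(C)C | intermediate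
21 | (2R,3S,3aR,4R)-4-formyl analogue of 20 (formyl trans to H-3a) | O=C(N4C(=O)OC[C@H]4Cc5ccccc5)[C@@H]1CC2=C([C@@]3(C)CCCC(C)(C)C3)CC[C@@H](C=O)[C@H]2[C@@H]1O[Si](C(C)C)(C(C)C)C(C)C | intermediate (not isolated)
22 | (2R,3S,3aR,4S)-4-formyl imide (formyl cis to H-3a) | O=C(N4C(=O)OC[C@H]4Cc5ccccc5)[C@@H]1CC2=C([C@@]3(C)CCCC(C)(C)C3)CC[C@H](C=O)[C@H]2[C@@H]1O[Si](C(C)C)(C(C)C)C(C)C | intermediate
23 | (2R,3S,3aR,4S)-4-(hydroxymethyl) imide | O=C(N4C(=O)OC[C@H]4Cc5ccccc5)[C@@H]1CC2=C([C@@]3(C)CCCC(C)(C)C3)CC[C@H](CO)[C@H]2[C@@H]1O[Si](C(C)C)(C(C)C)C(C)C | intermediate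
24 | (2R,3S,3aR,4S)-4-(butanoyloxymethyl) imide | O=C(N4C(=O)OC[C@H]4Cc5ccccc5)[C@@H]1CC2=C([C@@]3(C)CCCC(C)(C)C3)CC[C@H](COC(=O)CCC)[C@H]2[C@@H]1O[Si](C(C)C)(C(C)C)C(C)C | intermediate
25 | peroxy acid corresponding to 26 | OOC(=O)[C@@H]1CC2=C([C@@]3(C)CCCC(C)(C)C3)CC[C@H](COC(=O)CCC)[C@H]2[C@@H]1O[Si](C(C)C)(C(C)C)C(C)C | intermediate (not isolated)
26 | (2R,3S,3aR,4S)-4-(butanoyloxymethyl)-3-(triisopropylsilyloxy)-7-[(S)-1,3,3-trimethylcyclohexyl]-2,3,3a,4,5,6-hexahydro-1H-indene-2-carboxylic acid | OC(=O)[C@@H]1CC2=C([C@@]3(C)CCCC(C)(C)C3)CC[C@H](COC(=O)CCC)[C@H]2[C@@H]1O[Si](C(C)C)(C(C)C)C(C)C | intermediate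
27 | (2R,3S,3aR,4S)-4-(butanoyloxymethyl)-3-hydroxy-7-[(S)-1,3,3-trimethylcyclohexyl]-2,3,3a,4,5,6-hexahydro-1H-indene-2-carboxylic acid | OC(=O)[C@@H]1CC2=C([C@@]3(C)CCCC(C)(C)C3)CC[C@H](COC(=O)CCC)[C@H]2[C@@H]1O | intermediate
28 | mixed benzenesulfonic carboxylic anhydride of 27 | O=C(OS(=O)(=O)c4ccccc4)[C@@H]1CC2=C([C@@]3(C)CCCC(C)(C)C3)CC[C@H](COC(=O)CCC)[C@H]2[C@@H]1O | intermediate (not isolated)
29 | target (C2 R, C3 S, C3a R, C4 S, cyclohexyl C1 S) | CCCC(=O)OC[C@H]1CCC([C@@]2(C)CCCC(C)(C)C2)=C2C[C@H]3C(=O)O[C@H]3[C@@H]21 | target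

**Count and risks**
Total steps: 17. Longest linear sequence: 16 (steps 1–6 and 8–17; step 7 is a one-step branch).

Steps most likely to fail:

Step 11 (key step). What may go wrong: oxythallation at the tetrasubstituted alkene or at the doubly allylic C3a–H, or a hydride shift in place of the ring-bond shift, which would give a cycloheptanone. The fallback sets out from 19 and comes back at 21. Dihydroxylation with OsO4 (cat.)/NMO, which for steric reasons should take only the cis-disubstituted alkene and attack anti to the silyloxy group, would give the cis-4,5-diol F1. MsCl/2,4,6-collidine at −20 °C would sulfonylate the less hindered C5 hydroxyl to the monomesylate F2. Et3Al in CH2Cl2 at −78 °C would then trigger the semipinacol shift of the C3a–C4 bond to C5 (ring bond antiperiplanar to the mesylate) and give aldehyde 21, which is equilibrated as in step 12; the regioisomeric mesylate would converge on the same aldehyde.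

Step 12. What may go wrong: an unfavourable or unselective equilibrium between the two C4 epimers, since the preference for the equatorial formyl group is modest. The fallback sets out from 21 (either epimer serves) and comes back at 24. Butanoic anhydride, Et3N and DMAP at 60 °C would convert the aldehyde into the (E)-enol butyrate F3, erasing C4. Hydrogenation (H2, palladium on carbon, EtOAc, or [Rh(nbd)(dppb)]BF4) from the face opposite the silyloxy group and the imide would set C4 kinetically and deliver butyrate 24 directly; the hindered tetrasubstituted alkene should not be reduced.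

Step 15. What may go wrong: competing hydrolysis of the primary butyrate during the slow peroxide cleavage of the hindered ring-bound imide. The fallback sets out from 23 and comes back at 26. The LiOH/H2O2 cleavage would be run before the acylation and give the hydroxy acid F4. Butanoic anhydride/pyridine/DMAP would then acylate the primary alcohol, and aqueous work-up would hydrolyse the transient mixed anhydride to give 26.

Further compounds
F1 | step 11 | cis-4,5-diol of 19, both hydroxyls on the face anti to H-3a | O=C(N4C(=O)OC[C@H]4Cc5ccccc5)[C@@H]1CC2=C([C@@]3(C)CCCC(C)(C)C3)CC[C@@H](O)[C@@H](O)[C@H]2[C@@H]1O[Si](C(C)C)(C(C)C)C(C)C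
F2 | step 11 | 5-O-methanesulfonate of F1 | O=C(N4C(=O)OC[C@H]4Cc5ccccc5)[C@@H]1CC2=C([C@@]3(C)CCCC(C)(C)C3)CC[C@@H](OS(C)(=O)=O)[C@@H](O)[C@H]2[C@@H]1O[Si](C(C)C)(C(C)C)C(C)C
F3 | step 12 | (E)-enol butyrate of aldehyde 21/22 (exocyclic C4=CH–O–butanoyl) | O=C(N4C(=O)OC[C@H]4Cc5ccccc5)[C@@H]1CC2=C([C@@]3(C)CCCC(C)(C)C3)CC/C(=C\OC(=O)CCC)[C@H]2[C@@H]1O[Si](C(C)C)(C(C)C)C(C)C
F4 | step 15 | (2R,3S,3aR,4S)-4-(hydroxymethyl)-3-(triisopropylsilyloxy)-7-[(S)-1,3,3-trimethylcyclohexyl]-2,3,3a,4,5,6-hexahydro-1H-indene-2-carboxylic acid | OC(=O)[C@@H]1CC2=C([C@@]3(C)CCCC(C)(C)C3)CC[C@H](CO)[C@H]2[C@@H]1O[Si](C(C)C)(C(C)C)C(C)C
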